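## Plan

1. **Numbering and enabling feature.** C1 is the oxirane carbon bearing C7H2OBz, C2/C3 are the acetoxy carbons, C4/C5 the carbinol carbons, and C6 the oxirane CH. Around the cyclohexane every pair of neighbouring C–O bonds is trans except C1–O/C2–O. C1 is fully substituted, and C7–C1–C6 is a dihydroxyacetone unit. A cis-selective reductive coupling of a C1 ketone with a C2 aldehyde therefore makes the ring, the quaternary carbon and the only cis-diol in one event.
2. **Retrosynthetic cuts.** First the acyl–O bonds and the C6–O oxirane bond (back to a 1-OH/6-sulfonate pair on opposite faces), then C1–C2 (pinacol), then C5–C6 (aldol). This leaves 2,2-dimethyl-1,3-dioxan-5-one (C7–C1–C6) and a D-tartrate-derived C2–C5 aldehyde-ester.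
3. **Forward order.** C5–C6 joins the chain. C1–C2 closes the carbocycle, cis-fused to the dioxane. The dioxane is opened, and the oxirane closes in the penultimate step.
4. **Stereochemistry.** C3/C4 come from diethyl D-tartrate, C5/C6 from the (R)-proline anti-aldol, and C1/C2 from the samarium-bridged ketyl coupling. C6 is inverted when O1 displaces the C6 mesylate.

Key step: step 10

**Remarks on the chemistry**
- The target SMILES is read as [(1S,2R,3S,4R,5R,6S)-2,3-diacetoxy-4,5-dihydroxy-7-oxabicyclo[4.1.0]heptan-1-yl]methyl benzoate.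
- Face convention for carbocycles: the ring is drawn flat with C1→C6 clockwise. β is the face of C7 and α is the face of the oxirane oxygen. The target is then 1α,6α-epoxy, 2α-OAc, 3β-OAc, 4α-OH, 5β-OH.
- Assumption: diol 11 is carried as a mixture of epimers at the transient C1 carbinol, which step 9 removes. Its SMILES leaves that centre open.

## Route

Step 1
Reactants: 1 diethyl D-tartrate
Product: 3 diethyl (2S,3S)-2-hydroxy-3-[(4-methoxybenzyl)oxy]butanedioate, via stannylene acetal 2 (not isolated)
Conditions: Bu2SnO, toluene, reflux (Dean–Stark); then PMBCl, CsF, DMF, rt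
Reagents that add atoms: 4-methoxybenzyl chloride, COc1ccc(CCl)cc1; dibutyltin oxide, CCCC[Sn](=O)CCCC (atoms kept only in intermediate 2)
Why: Stannylene-acetal mono-O-alkylation: tin activation lets only one oxygen be alkylated, and because the two hydroxyls of C2-symmetric 1 are equivalent a single mono-ether results with both tartrate stereocentres (future C3 and C4) untouched.

Step 2
Reactants: 3 mono-PMB tartrate
Product: 4 ethyl (2S,3R)-3,4-dihydroxy-2-[(4-methoxybenzyl)oxy]butanoate
Conditions: BH3·SMe2 (1.05 equiv), NaBH4 (5 mol %), THF, 0 °C → rt; MeOH quench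
Reagents that add atoms: none
Why: Hydroxyl-directed ester reduction with borane and catalytic borohydride: the free C4 hydroxyl forms an alkoxyborane that delivers hydride through a five-membered chelate to the neighbouring C5 ester only, so the C2 ester beside the PMB ether is kept as the latent aldehyde and no stereocentre is touched.

Step 3
Reactants: 4 diol ester
Product: 5 ethyl (2S,3R)-3-hydroxy-2-[(4-methoxybenzyl)oxy]-4-[(triethylsilyl)oxy]butanoate
Conditions: TESCl (1.05 equiv), imidazole, CH2Cl2, −40 → −20 °C
Reagents that add atoms: chlorotriethylsilane, CC[Si](Cl)(CC)CC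
Why: Chemoselective silylation: the unhindered primary C5 hydroxyl reacts much faster at low temperature than the flanked secondary C4 hydroxyl, and capping it also stops γ-lactonisation onto the C2 ester.

Step 4
Reactants: 5 primary TES ether
Product: 6 ethyl (2S,3R)-3-[(tert-butyldimethylsilyl)oxy]-2-[(4-methoxybenzyl)oxy]-4-[(triethylsilyl)oxy]butanoate
Conditions: TBSOTf, 2,6-lutidine, CH2Cl2, −78 → 0 °C
Reagents that add atoms: tert-butyldimethylsilyl triflate, CC(C)(C)[Si](C)(C)OS(=O)(=O)C(F)(F)F
Why: Silyl triflate etherification under a hindered non-nucleophilic base installs the robust C4 silyl ether without disturbing the TES ether, the ester or the adjacent stereocentres.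

Step 5
Reactants: 6 TES/TBS bis-silyl ether
Product: 7 ethyl (2S,3S)-3-[(tert-butyldimethylsilyl)oxy]-2-[(4-methoxybenzyl)oxy]-4-oxobutanoate
Conditions: (COCl)2, DMSO, CH2Cl2, −78 → −40 °C; Et3N, −78 → 0 °C
Reagents that add atoms: none
Why: Swern oxidation applied directly to a primary triethylsilyl ether: the activated DMSO reagent exchanges the exposed primary TES group for the alkoxysulfonium ion, which collapses to the C5 aldehyde, while the secondary TBS ether is inert and a free γ-hydroxy ester is never liberated.

Step 6
Reactants: 7 C2–C5 aldehyde-ester; 8 2,2-dimethyl-1,3-dioxan-5-one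
Product: 9 ethyl (2S,3R,4S)-3-[(tert-butyldimethylsilyl)oxy]-4-[(4R)-2,2-dimethyl-5-oxo-1,3-dioxan-4-yl]-4-hydroxy-2-[(4-methoxybenzyl)oxy]butanoate (C5/C6 anti, C4/C5 syn)
Conditions: (R)-proline (30 mol %), DMF, 2–4 °C
Reagents that add atoms: none
Why: Proline-catalysed direct (enamine) aldol addition of the dihydroxyacetone acetonide: the ring-locked E-enamine of 8 attacks the acid-activated aldehyde in a chair-like hydrogen-bonded transition state that gives the anti adduct, (R)-proline fixing (6R) and the C5 carbinol in the 4,5-syn (tagatose-type) sense, the catalyst having to override only the weak facial bias expected of a threo-α,β-dioxygenated aldehyde toward an E-enamine.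

Step 7
Reactants: 9 aldol adduct
Product: 10 ethyl (2S,3S,4S)-3,4-bis[(tert-butyldimethylsilyl)oxy]-4-[(4R)-2,2-dimethyl-5-oxo-1,3-dioxan-4-yl]-2-[(4-methoxybenzyl)oxy]butanoate
Conditions: TBSOTf, 2,6-lutidine, CH2Cl2, −78 → −20 °C
Reagents that add atoms: tert-butyldimethylsilyl triflate, CC(C)(C)[Si](C)(C)OS(=O)(=O)C(F)(F)F
Why: Low-temperature silyl triflate etherification caps the β-hydroxy ketone faster than retro-aldol, C6 epimerisation or enol silylation can occur, so C5 and C6 are preserved.

Step 8
Reactants: 10 keto-ester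
Product: 11 diol with C2 as CH2OH and C1 as ring carbinol (both C1 epimers), O3 PMB, O4/O5 TBS, O6/O7 acetonide
Conditions: LiBH4, THF, 0 °C → rt
Reagents that add atoms: none
Why: Borohydride reduction takes the α-alkoxy ester to the C2 primary alcohol and unavoidably the C1 ketone to the carbinol while silyl ethers, PMB ether and acetal are inert; the new C1 centre (axial hydride attack, equatorial alcohol expected to prevail) is of no consequence because step 9 removes it.

Step 9
Reactants: 11 diol
Product: 12 (2S,3S,4S)-3,4-bis[(tert-butyldimethylsilyl)oxy]-4-[(4R)-2,2-dimethyl-5-oxo-1,3-dioxan-4-yl]-2-[(4-methoxybenzyl)oxy]butanal (C1 ketone, C2 aldehyde)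
Conditions: Dess–Martin periodinane, NaHCO3, CH2Cl2, 0 °C → rt; used without chromatography
Reagents that add atoms: none
Why: Double Dess–Martin oxidation gives the 1,6-keto-aldehyde under buffered, essentially non-basic conditions, so the α-stereocentres C3 and C6 should not epimerise and no β-silyloxy group should be eliminated.

Step 10
Reactants: 12 keto-aldehyde
Product: 13 carbocyclic cis-diol: 1α-OH, 2α-OH, 3β-OPMB, 4α-OTBS, 5β-OTBS, with 6β-O and O7 (C7 β on C1) joined as the isopropylidene acetal of a cis-fused 1,3-dioxane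
Conditions: SmI2 (3 equiv), t-BuOH (3 equiv), THF, −78 → −20 °C, slow addition of 12
Reagents that add atoms: none
Why: SmI2 transfers one electron to each carbonyl (the C2 aldehyde first), and the two ketyls, held on samarium(III), combine at carbon to form the C1–C2 bond and a cyclic samarium diolate that t-BuOH and work-up protonate. The closest known reaction type is the SmI2 intramolecular pinacol coupling of carbohydrate-derived 1,6-dicarbonyl compounds to cis-diol cyclitols. The one new ring, the cyclohexane, closes 6-exo-trig with respect to either carbonyl through a chair that keeps O3, O4 and O5 equatorial and leaves the dioxane cis-fused. C1 is controlled by the C6 stereocentre: the tether sits equatorially on the dioxanone chair and the new bond enters axially, so that C1–O(Sm) ends antiperiplanar to the C6–O bond (1α-OH against 6β-O), the arrangement of least dipole repulsion. C2 is controlled by the samarium bridge, which holds C2–O cis to C1–O, and by C3, whose OPMB group the C2–O bond avoids (trans), so both preferences point to the same 1α,2α-diol. The step needs coupling to outrun α-C–O cleavage and simple reduction, which is secured by poor (ether, not acyloxy) leaving groups beside both carbonyls, the absence of HMPA, low temperature, only a weak proton source and high dilution.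

Step 11
Reactants: 13 pinacol product
Product: 14 1α,2α,3β-triol (4α,5β-bis-TBS ether, 6β,7-O-isopropylidene)
Conditions: DDQ, CH2Cl2–pH 7 buffer (10:1), 0 °C → rt
Reagents that add atoms: none
Why: Oxidative PMB cleavage (benzylic hydride abstraction by DDQ, then hydrolysis of the hemiacetal) is neutral and leaves silyl ethers, acetal and free hydroxyls untouched, water suppressing capture of the benzylic cation by the trans C2 hydroxyl.

Step 12
Reactants: 14 triol
Product: 15 2α,3β-diacetate with free tertiary 1α-OH
Conditions: Ac2O, pyridine, DMAP (cat.), CH2Cl2, 0 °C → rt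
Reagents that add atoms: acetic anhydride, CC(=O)OC(C)=O
Why: Chemoselective acylation: the two equatorial secondary hydroxyls are acetylated in one operation while the axial tertiary C1 hydroxyl reacts far more slowly and stays free for the later ring closure.

Step 13
Reactants: 15 diacetate acetonide
Product: 16 1α,6β,7-triol (2α,3β-diacetate, 4α,5β-bis-TBS ether)
Conditions: AcOH–H2O (4:1), 40 °C
Reagents that add atoms: none
Why: Mild acid hydrolysis of an isopropylidene acetal: the 1,3-dioxane acetonide with its axial methyl group is much more labile than flanked secondary TBS ethers, and acetates neither cleave nor migrate readily in weakly acidic water.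

Step 14
Reactants: 16 triol; 17 benzoyl chloride
Product: 18 7-benzoate 1α,6β-diol
Conditions: BzCl (1.1 equiv), pyridine, CH2Cl2, −20 → 0 °C
Reagents that add atoms: benzoyl chloride 17, O=C(Cl)c1ccccc1
Why: Selective acylation of the primary C7 hydroxyl, which outcompetes the axial, doubly flanked secondary C6 hydroxyl and the tertiary C1 hydroxyl at low temperature.

Step 15
Reactants: 18 benzoate diol
Product: 20 4α,5β-bis-TBS ether of the target (1α,6α-oxirane), via C6 mesylate 19 (not isolated)
Conditions: MsCl, Et3N, CH2Cl2, 0 °C; then DBU, 0 → 40 °C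
Reagents that add atoms: methanesulfonyl chloride, CS(=O)(=O)Cl (atoms kept only in intermediate 19)
Why: Sulfonylation (via sulfene, little affected by hindrance) of the only acylable hydroxyl followed by intramolecular Williamson-type SN2 closure: in the ground-state chair 1α-OH and 6β-OMs are trans-diaxial with all other groups equatorial, so O1 displaces the mesylate with inversion at C6 under a non-nucleophilic amidine base that spares the three esters.

Step 16
Reactants: 20 bis-TBS epoxide
Product: 21 target, [(1S,2R,3S,4R,5R,6S)-2,3-diacetoxy-4,5-dihydroxy-7-oxabicyclo[4.1.0]heptan-1-yl]methyl benzoate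
Conditions: HF·pyridine, pyridine, THF, 0 °C → rt
Reagents that add atoms: none
Why: Fluoride desilylation in a weakly acidic buffered medium frees O4 and O5 without generating alkoxides, so acetyl migration (O3→O4) and epoxide migration from the trans C5 oxygen are avoided, and the oxirane, deactivated by three neighbouring C–O bonds, should resist opening.

## Compound list

1 | diethyl D-tartrate | CCOC(=O)[C@@H](O)[C@H](O)C(=O)OCC | starting material
2 | diethyl (4S,5S)-2,2-dibutyl-1,3,2-dioxastannolane-4,5-dicarboxylate | CCOC(=O)[C@H]1O[Sn](CCCC)(CCCC)O[C@@H]1C(=O)OCC | intermediate (not isolated)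
3 | diethyl (2S,3S)-2-hydroxy-3-[(4-methoxybenzyl)oxy]butanedioate | CCOC(=O)[C@@H](OCc1ccc(OC)cc1)[C@H](O)C(=O)OCC | intermediate
4 | ethyl (2S,3R)-3,4-dihydroxy-2-[(4-methoxybenzyl)oxy]butanoate | CCOC(=O)[C@@H](OCc1ccc(OC)cc1)[C@H](O)CO | intermediate
5 | ethyl (2S,3R)-3-hydroxy-2-(PMB-oxy)-4-(TES-oxy)butanoate | CCOC(=O)[C@@H](OCc1ccc(OC)cc1)[C@H](O)CO[Si](CC)(CC)CC | intermediate
6 | ethyl (2S,3R)-3-(TBS-oxy)-2-(PMB-oxy)-4-(TES-oxy)butanoate | CCOC(=O)[C@@H](OCc1ccc(OC)cc1)[C@H](O[Si](C)(C)C(C)(C)C)CO[Si](CC)(CC)CC | intermediate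
7 | ethyl (2S,3S)-3-(TBS-oxy)-2-(PMB-oxy)-4-oxobutanoate | CCOC(=O)[C@@H](OCc1ccc(OC)cc1)[C@H](O[Si](C)(C)C(C)(C)C)C=O | intermediate
8 | 2,2-dimethyl-1,3-dioxan-5-one | CC1(C)OCC(=O)CO1 | starting material
9 | anti-aldol adduct (free C5-OH) | CCOC(=O)[C@@H](OCc1ccc(OC)cc1)[C@H](O[Si](C)(C)C(C)(C)C)[C@@H](O)[C@H]1OC(C)(C)OCC1=O | intermediate
10 | O4,O5-bis-TBS keto-ester | CCOC(=O)[C@@H](OCc1ccc(OC)cc1)[C@H](O[Si](C)(C)C(C)(C)C)[C@@H](O[Si](C)(C)C(C)(C)C)[C@H]1OC(C)(C)OCC1=O | intermediate
11 | C1,C2-diol (C1 epimers) | OC[C@@H](OCc1ccc(OC)cc1)[C@H](O[Si](C)(C)C(C)(C)C)[C@@H](O[Si](C)(C)C(C)(C)C)[C@H]1OC(C)(C)OCC1O | intermediate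
12 | keto-aldehyde (pinacol precursor) | O=C[C@@H](OCc1ccc(OC)cc1)[C@H](O[Si](C)(C)C(C)(C)C)[C@@H](O[Si](C)(C)C(C)(C)C)[C@H]1OC(C)(C)OCC1=O | intermediate
13 | 1α,2α-diol carbocycle cis-fused to the dioxane | COc1ccc(cc1)CO[C@H]1[C@H](O[Si](C)(C)C(C)(C)C)[C@@H](O[Si](C)(C)C(C)(C)C)[C@H]2OC(C)(C)OC[C@@]2(O)[C@@H]1O | intermediate
14 | 1α,2α,3β-triol | O[C@H]1[C@H](O[Si](C)(C)C(C)(C)C)[C@@H](O[Si](C)(C)C(C)(C)C)[C@H]2OC(C)(C)OC[C@@]2(O)[C@@H]1O | intermediate
15 | 2α,3β-diacetate, 1α-OH free | CC(=O)O[C@H]1[C@H](O[Si](C)(C)C(C)(C)C)[C@@H](O[Si](C)(C)C(C)(C)C)[C@H]2OC(C)(C)OC[C@@]2(O)[C@@H]1OC(C)=O | intermediate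
16 | 1α,6β,7-triol diacetate | CC(=O)O[C@H]1[C@H](O[Si](C)(C)C(C)(C)C)[C@@H](O[Si](C)(C)C(C)(C)C)[C@@H](O)[C@@](O)(CO)[C@@H]1OC(C)=O | intermediate
17 | benzoyl chloride | O=C(Cl)c1ccccc1 | starting material
18 | 7-benzoate 1α,6β-diol | CC(=O)O[C@H]1[C@H](O[Si](C)(C)C(C)(C)C)[C@@H](O[Si](C)(C)C(C)(C)C)[C@@H](O)[C@@](O)(COC(=O)c2ccccc2)[C@@H]1OC(C)=O | intermediate
19 | 6β-mesylate | CC(=O)O[C@H]1[C@H](O[Si](C)(C)C(C)(C)C)[C@@H](O[Si](C)(C)C(C)(C)C)[C@@H](OS(C)(=O)=O)[C@@](O)(COC(=O)c2ccccc2)[C@@H]1OC(C)=O | intermediate (not isolated)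
20 | 1α,6α-oxirane, 4α,5β-bis-TBS ether | CC(=O)O[C@H]1[C@H](O[Si](C)(C)C(C)(C)C)[C@@H](O[Si](C)(C)C(C)(C)C)[C@@H]2O[C@]2(COC(=O)c2ccccc2)[C@@H]1OC(C)=O | intermediate
21 | [(1S,2R,3S,4R,5R,6S)-2,3-diacetoxy-4,5-dihydroxy-7-oxabicyclo[4.1.0]heptan-1-yl]methyl benzoate | CC(=O)O[C@H]1[C@H](O)[C@@H](O)[C@@H]2O[C@]2(COC(=O)c2ccccc2)[C@@H]1OC(C)=O | target

## Step count

Total step count: 16. Longest linear sequence: 16 steps (1 → 21); 8 and 17 are bought.

## Steps most likely to fail

**Step 10.** A ketyl, or the samarium enolate formed after a second electron transfer, may expel an α-alkoxy group. This could be a ring C–O bond of the dioxanone or the OPMB group beside the aldehyde. The carbonyls may also be merely reduced, or the facial preference may erode toward trans-fused or trans-diol isomers. The fallback sets out from 12. Double Wittig methylenation (Ph3P=CH2, THF, −78 → 0 °C) gives the 1,7-diene F1. Ring-closing metathesis with the second-generation Grubbs catalyst joins the same two carbons as a C1=C2 alkene in the dioxane-fused cyclohexene F2. Catalytic OsO4/NMO then adds both oxygens syn from the α-face, anti to the two β-oriented allylic C–O bonds at C3 and C6. The route is rejoined at 13.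

**Step 6.** The catalyst works against the aldehyde's own Felkin-type preference. Conversion may therefore be slow, facial selectivity may be poor, and the long reaction time may allow β-elimination or C4 epimerisation through the aldehyde enamine. The fallback replaces catalytic control by a covalently bound, removable controller on the ketone and sets out from 8.
- Condensation of 8 with (R)-1-amino-2-(methoxymethyl)pyrrolidine gives the RAMP hydrazone F3.
- Deprotonation (t-BuLi, THF, −78 °C) and C-silylation with TBSOTf give the α-silyl hydrazone F4.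
- Aqueous oxalic acid releases (R)-4-(tert-butyldimethylsilyl)-2,2-dimethyl-1,3-dioxan-5-one F5.
- Enolisation of F5 with Cy2BCl/Et3N toward the free CH2 and addition of 7 through a Zimmerman–Traxler chair give the anti aldol formed trans to the silyl group, the 4,6-trans silylated aldol F6.
- Buffered fluoride removes the α-keto C–Si bond faster than the secondary O–Si bond, and the route is rejoined at 9.

**Step 15.** Sulfonylation of the axial, doubly flanked C6 hydroxyl may be sluggish. Once base is present, acetyl or benzoyl migration onto the tertiary C1 oxygen may compete with ring closure and scramble the esters. The fallback sets out from 18 and avoids both the sulfonate and the base. Mitsunobu cyclodehydration of the trans-diaxial diol (PPh3, DIAD, toluene, rt → 60 °C) activates the secondary C6 oxygen as an oxyphosphonium ion. The neutral C1 hydroxyl displaces it with inversion, which rejoins the route at 20. This fallback makes no new compound (F0).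

## Further compounds

F1 | step 10 | 1,7-diene from double methylenation of 12 | C=C[C@@H](OCc1ccc(OC)cc1)[C@H](O[Si](C)(C)C(C)(C)C)[C@@H](O[Si](C)(C)C(C)(C)C)[C@H]1OC(C)(C)OCC1=C
F2 | step 10 | dioxane-fused C1=C2 cyclohexene | COc1ccc(cc1)CO[C@H]1[C@H](O[Si](C)(C)C(C)(C)C)[C@@H](O[Si](C)(C)C(C)(C)C)[C@H]2OC(C)(C)OCC2=C1
F3 | step 6 | RAMP hydrazone of 8 | COC[C@H]1CCCN1N=C1COC(C)(C)OC1
F4 | step 6 | α-silyl RAMP hydrazone | COC[C@H]1CCCN1N=C1COC(C)(C)O[C@@H]1[Si](C)(C)C(C)(C)C
F5 | step 6 | (R)-4-(tert-butyldimethylsilyl)-2,2-dimethyl-1,3-dioxan-5-one | O=C1COC(C)(C)O[C@@H]1[Si](C)(C)C(C)(C)C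
F6 | step 6 | 4,6-trans silylated anti-aldol | CCOC(=O)[C@@H](OCc1ccc(OC)cc1)[C@H](O[Si](C)(C)C(C)(C)C)[C@@H](O)[C@H]1OC(C)(C)O[C@H]([Si](C)(C)C(C)(C)C)C1=O
F0 | step 15 | none | none
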